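The runs were computed from invented constants; scatter was added.

To judge whether 10 h is long enough for this flask, count what is left, not what is made.

| flask | substrate | reagent | catalyst | remark | time |
|---|---|---|---|---|---|
| north-west | 0.28 M | 1.2 equiv (fed, over 40 min) | 0.5 mol% | run made earlier; the fed solution adds 0.50 times the starting volume |  |
| east | 0.44 M | 1.2 equiv (fed, over 40 min) | 0.5 mol% | run made earlier; the fed solution adds 0.50 times the starting volume |  |
| south | 0.20 M | 1.2 equiv (fed, over 40 min) | 0.25 mol% | run made earlier; the fed solution adds 0.50 times the starting volume |  |
| flask | 0.20 M | 1.20 equiv (fed, over 40 min) | 0.5 mol% | the fed solution adds 0.50 times the starting volume | 10 h |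

| run | time / h | substrate / % | target / % |
|---|---|---|---|
| north-west | 0.833 | 80 | 9 |
| north-west | 2.00 | 69 | 22 |
| north-west | 4.00 | 56 | 35 |
| north-west | 6.00 | 47 | 45 |
| east | 1.50 | 61 | 30 |
| east | 3.00 | 47 | 50 |
| east | 5.00 | 31 | 64 |
| east | 6.00 | 26 | 69 |
| south | 0.833 | 86 | 0 |
| south | 2.00 | 81 | 5 |
| south | 4.00 | 77 | 11 |
| south | 6.00 | 71 | 18 |

(standard deviation of a reading: 1.5 percentage points)

- amounts are per litre of the starting volume; all of the dose is in the solution fed
- the numbers in the tables scatter with a standard deviation of 1.5 percentage points

- share of the substrate used up at 10 h
- target at 10 h, in percent of the substrate charged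
- intermediate at 10 h, in percent of the substrate charged

The substrate curve of the south run opens steeply: substrate is down to 86% at 0.833 h with target at 0%. The gap in that balance, read as intermediate, stands to substrate as 0.163. My reckoning therefore treats substrate and intermediate as one pool, so the first knee in this flask, reckoned with no target formed, lies near substrate 86.0%.

Target is then taken as first order in reagent, in pool and in catalyst. After the feed, reagent and pool differ by a fixed excess, so at fixed equivalents the logarithm of their ratio is reckoned to rise in a straight line:

r = [reagent] / ([substrate] + [intermediate])

ln r = ln(equivalents) + m · (t − half the dosing time)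

The slopes between readings, scaled to this flask by loading times starting [substrate] squared, are 0.0104 h⁻¹ (north-west), 0.0113 h⁻¹ (east) and 0.0136 h⁻¹ (south). Their mean is m = 0.0118 h⁻¹, the clock rate, the rise of ln r per hour at this flask's charges.

From ln r = 0.182, this flask reaches at 10 h:

ln r = 0.296, target 42.0%, substrate 49.9%, intermediate 8.12%

By this reckoning target passes substrate at 46.2%, near 11.7 h, later than the asked time. The level ahead is the substrate charge, substrate being the limiting reagent at 1.20 equiv.

The forecast gives conversion 50%, target 42% and intermediate 8%, on the ground that “the intermediate appears to sit in fast equilibrium with substrate”.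

The flask gives conversion 50.6%, target 42.4% and intermediate 8.23%.

    substrate + catalyst ⇌ catalyst + intermediate (K = 0.170, k = 0.980 M⁻¹ s⁻¹)
    reagent + catalyst + intermediate → catalyst + target (k = 1.30 M⁻² s⁻¹)

At 2.31 h the intermediate in this flask falls back 31 times faster than it goes on, and at 10.0 h the first step, both ways together, relaxes with a half-life of 2.57 min, short against 10 h. At 10.0 h intermediate 8.23% stands beside substrate 49.4%, a ratio of 0.167.

For the same flask read at 4.0 h, the clock rate gives ln r = 0.226, so target 20.9%. The computed neighbour holds target 21.4%.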